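**Retrosynthetic overview**

1. Oxane numbering used here: O1, C2 (aryl), C3 (cinnamyl), C4, C5 (bears CH(OH)Ar), C6. The four stereocentres form a C2-symmetric array about C4: both Ar–CH(O)–CH(CH2–) units are (R) at the benzylic carbon and anti. The target is therefore a (1R,2R,4R,5R)-2,4-bis(hydroxymethyl)-1,5-diarylpentane-1,5-diol in which one CH2–O is tied to the distal benzylic oxygen (the oxane) and the other CH2 carries the styryl group.
2. Late disconnections: styryl–CH2 bond (Ni cross-electrophile coupling) and O1–C6 (6-exo Williamson closure of the symmetric bis-tosylate; the only ring closure of the target, and the step that breaks the symmetry).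
3. All four stereocentres come from an achiral bis-enone: two-fold CBS reduction (catalyst control), then two-fold anti-selective 9-BBN hydroboration (substrate control, two centres in one event).
4. Key disconnection C2–C3 and C4–C5: C2 and the exocyclic carbinol carbon are both aryl-bearing C–O carbons, 1,5-related through C3–C4–C5. At the ketone level this chain is a 1,5-diaryl-1,5-dione, i.e. a symmetric 1,3-diaryl-1,3-dione (C2 bonded to C5) with a C3–C4 unit inserted. This is the retron of a de Mayo photocycloaddition/retro-aldol with ethylene.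
5. Ring order: transient cyclobutane (step 4, opened in the same step), then the oxane (step 9).

Key step: step 4

Assumption: in the oxazaborolidine reduction of the aryl 1-substituted-vinyl ketones the aryl group is taken to act as the larger group, as in aryl alkyl ketones; the (S)-catalyst is therefore specified for the (R)-carbinols.

**Route**

Step 1
Reactants: 1 4'-hydroxyacetophenone
Product: 2 1-[4-(triisopropylsilyloxy)phenyl]ethan-1-one
Conditions: TIPSCl, imidazole, DMF, rt
Reagents that add atoms: triisopropylsilyl chloride, CC(C)[Si](Cl)(C(C)C)C(C)C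
Why: Imidazole-promoted O-silylation of the phenol; the bulky aryl TIPS ether is chosen to survive the amide base, borane, alkoxide and Ni/Mn steps and to come off with fluoride at the end.

Step 2
Reactants: 3 methyl 4-hydroxybenzoate
Product: 4 methyl 4-(triisopropylsilyloxy)benzoate
Conditions: TIPSCl, imidazole, DMF, rt
Reagents that add atoms: triisopropylsilyl chloride, CC(C)[Si](Cl)(C(C)C)C(C)C
Why: Same phenol silylation, giving the non-enolisable ester partner for the Claisen condensation.

Step 3
Reactants: 2 1-[4-(triisopropylsilyloxy)phenyl]ethan-1-one; 4 methyl 4-(triisopropylsilyloxy)benzoate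
Product: 5 1,3-bis[4-(triisopropylsilyloxy)phenyl]propane-1,3-dione
Conditions: LiHMDS (2.2 equiv), THF, −78 °C; then 4, −78 °C → rt; sat. aq. NH4Cl
Reagents that add atoms: none
Why: Crossed Claisen condensation of the ketone enolate with the non-enolisable ester, driven by deprotonation of the product diketone, which should exist almost entirely as the hydrogen-bonded enol.

Step 4
Reactants: 5 1,3-bis[4-(triisopropylsilyloxy)phenyl]propane-1,3-dione; 6 ethylene
Product: 8 1,5-bis[4-(triisopropylsilyloxy)phenyl]pentane-1,5-dione, via cyclobutanol photoadduct 7 (not isolated)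
Conditions: hν (365 nm, Pyrex), ethylene (3 bar), degassed MeCN, 5 °C
Reagents that add atoms: none
Why: De Mayo reaction: excitation of the chelated enol of 5 (a locked cis-enone chromophore) is followed by stepwise [2+2] photocycloaddition to ethylene through a 1,4-biradical, whose recombination closes the only ring formed here, the cyclobutane of 7. The β-hydroxy ketone 7 then opens by retro-aldol cleavage of the bond between its carbinol carbon and the aroyl-bearing carbon, driven by release of cyclobutane strain and formation of a second aryl ketone, so that ethylene ends up inserted between the former enol carbon (C2) and the former central carbon (C5) and the C2–C3 and C4–C5 bonds are made together. The closest known reaction type is the photoaddition of enolised 1,3-diketones (and their BF2 chelates) to alkenes with fragmentation to 1,5-diketones. No ring of the target is closed and no stereocentre survives, since both stereocentres of 7 are destroyed on ring opening. The step needs chemoselectivity only: both partners are symmetric, so there is no head-to-head/head-to-tail question, and a single ethylene should be taken up because 8 is no longer an enolised 1,3-diketone and absorbs only weakly at 365 nm.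

Step 5
Reactants: 8 1,5-bis[4-(triisopropylsilyloxy)phenyl]pentane-1,5-dione
Product: 9 2,4-dimethylidene-1,5-bis[4-(triisopropylsilyloxy)phenyl]pentane-1,5-dione
Conditions: (CH2O)n (6 equiv), i-Pr2NH·CF3CO2H (2 equiv), CF3CO2H (0.2 equiv), THF, 60 °C; crude 9 kept cold and used directly
Reagents that add atoms: formaldehyde (as paraformaldehyde), C=O
Why: Two-fold Mannich-type α-methylenation (aminomethylation then β-elimination of the amine) at the two equivalent α-CH2 groups, which installs the future C6 and the future cinnamyl CH2 in one operation; mild conditions are used so the skipped bis-enone does not isomerise into conjugation.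

Step 6
Reactants: 9 2,4-dimethylidene-1,5-bis[4-(triisopropylsilyloxy)phenyl]pentane-1,5-dione
Product: 10 (1R,5R)-2,4-dimethylidene-1,5-bis[4-(triisopropylsilyloxy)phenyl]pentane-1,5-diol
Conditions: (S)-2-methyl-CBS-oxazaborolidine (30 mol %), catecholborane (3 equiv), toluene, −78 °C; MeOH quench; chromatography to remove the meso diol
Reagents that add atoms: none
Why: Corey–Bakshi–Shibata reduction: hydride is delivered within the ketone–oxazaborolidine–borane complex, so both carbinol centres should be set (R) under catalyst control (the α-substituent disfavours 1,4-reduction), and because the two reductions are independent the minor sense should end mainly in the separable meso diol, which upgrades the enantiopurity of the C2-symmetric diol.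

Step 7
Reactants: 10 (1R,5R)-2,4-dimethylidene-1,5-bis[4-(triisopropylsilyloxy)phenyl]pentane-1,5-diol
Product: 12 (1R,2R,4R,5R)-2,4-bis(hydroxymethyl)-1,5-bis[4-(triisopropylsilyloxy)phenyl]pentane-1,5-diol, via fourfold 9-BBN adduct 11 (not isolated)
Conditions: 9-BBN (5 equiv), THF, 0 °C → rt; then aq. NaOAc, 30% H2O2, 0 °C → rt
Reagents that add atoms: hydrogen peroxide, OO (oxygen of both CH2OH groups); 9-borabicyclo[3.3.1]nonane, B1C2CCCC1CCC2 (its atoms stay only in intermediate 11)
Why: Hydroboration–oxidation of the two 1,1-disubstituted alkenes with the bulky borane should follow the Still–Barrish model (carbinol H eclipsing the alkene to minimise A1,3 strain, borane anti to the aryl group), so each new centre (future C3 and C5) is formed anti to its neighbouring carbinol, with boron at the terminal carbon.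

Step 8
Reactants: 12 (1R,2R,4R,5R)-2,4-bis(hydroxymethyl)-1,5-bis[4-(triisopropylsilyloxy)phenyl]pentane-1,5-diol
Product: 13 bis(4-methylbenzenesulfonate) of the two primary hydroxyls of 12
Conditions: TsCl (2.1 equiv), Et3N, Me3N·HCl (cat.), CH2Cl2, 0 °C
Reagents that add atoms: 4-methylbenzenesulfonyl chloride, Cc1ccc(cc1)S(Cl)(=O)=O
Why: Selective sulfonylation: the two primary hydroxyls should react much faster than the hindered secondary benzylic ones, giving the C2-symmetric bis-tosylate without touching a stereocentre.

Step 9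
Reactants: 13 bis(4-methylbenzenesulfonate) of the two primary hydroxyls of 12
Product: 14 {(2R,3R,5R)-5-[(R)-hydroxy(4-triisopropylsilyloxyphenyl)methyl]-2-(4-triisopropylsilyloxyphenyl)oxan-3-yl}methyl 4-methylbenzenesulfonate
Conditions: NaH (1.0 equiv), THF, 0 °C → rt
Reagents that add atoms: none
Why: Intramolecular Williamson etherification (6-exo-tet): either alkoxide of the symmetric bis-tosylate attacks its 1,5-related CH2OTs and both modes give the same oxane with all four stereocentres retained (no bond to a stereocentre is broken); the 4-exo closure to an oxetane is kinetically disfavoured and a second closure to the bicyclic diether is held back by using one equivalent of base.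

Step 10
Reactants: 15 (E)-4-hydroxycinnamic acid
Product: 17 (E)-3-[4-(triisopropylsilyloxy)phenyl]prop-2-enoic acid, via silyl ester 16 (not isolated)
Conditions: TIPSCl (2.2 equiv), imidazole, DMF, rt; then AcOH–THF–H2O, rt
Reagents that add atoms: triisopropylsilyl chloride, CC(C)[Si](Cl)(C(C)C)C(C)C
Why: Exhaustive silylation followed by selective hydrolysis of the much more labile silyl ester, leaving the aryl silyl ether.

Step 11
Reactants: 17 (E)-3-[4-(triisopropylsilyloxy)phenyl]prop-2-enoic acid
Product: 18 (E)-1-(2-bromoethenyl)-4-(triisopropylsilyloxy)benzene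
Conditions: NBS (1.05 equiv), LiOAc (0.1 equiv), MeCN–H2O (97:3), rt
Reagents that add atoms: N-bromosuccinimide, O=C1CCC(=O)N1Br
Why: Catalytic Hunsdiecker-type decarboxylative bromination, which works well for electron-rich cinnamic acids and should give the (E)-bromoalkene.

Step 12
Reactants: 14 {(2R,3R,5R)-5-[(R)-hydroxy(4-triisopropylsilyloxyphenyl)methyl]-2-(4-triisopropylsilyloxyphenyl)oxan-3-yl}methyl 4-methylbenzenesulfonate; 18 (E)-1-(2-bromoethenyl)-4-(triisopropylsilyloxy)benzene
Product: 20 tris(triisopropylsilyl) ether of the target, via primary iodide 19 (not isolated)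
Conditions: NiBr2·glyme (10 mol %), 4,4'-di-tert-butyl-2,2'-bipyridine (10 mol %), NaI (1.5 equiv), Mn powder (2 equiv), DMA, 50 °C
Reagents that add atoms: sodium iodide, [Na+].[I-] (iodine only in intermediate 19)
Why: Nickel-catalysed reductive cross-electrophile coupling of an alkenyl bromide with a primary alkyl iodide formed in situ from the tosylate (Finkelstein exchange); it tolerates the free secondary alcohol and the silyl ethers and should transfer the alkenyl group with retention of the E geometry.

Step 13
Reactants: 20 tris(triisopropylsilyl) ether of the target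
Product: 21 (R)-{(2R,3S,5R)-3-[(E)-3-(4-hydroxyphenyl)prop-2-enyl]-2-(4-hydroxyphenyl)oxan-5-yl}(4-hydroxyphenyl)methanol (target, numbering as in the overview)
Conditions: TBAF (3.3 equiv), AcOH (3.3 equiv), THF, 0 °C
Reagents that add atoms: none
Why: Fluoride cleavage of the three aryl silyl ethers under acetic acid buffering, which keeps the medium near neutral so that the 4-hydroxybenzylic ether and alcohol should not ionise (no epimerisation at C2 through a quinone methide) and the styrene is untouched.

**Compound list**

1 | 4'-hydroxyacetophenone | CC(=O)c1ccc(O)cc1 | starting material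
2 | 1-[4-(triisopropylsilyloxy)phenyl]ethan-1-one | CC(=O)c1ccc(O[Si](C(C)C)(C(C)C)C(C)C)cc1 | intermediate
3 | methyl 4-hydroxybenzoate | COC(=O)c1ccc(O)cc1 | starting material
4 | methyl 4-(triisopropylsilyloxy)benzoate | COC(=O)c1ccc(O[Si](C(C)C)(C(C)C)C(C)C)cc1 | intermediate
5 | 1,3-bis[4-(triisopropylsilyloxy)phenyl]propane-1,3-dione (enolised) | O=C(CC(=O)c1ccc(O[Si](C(C)C)(C(C)C)C(C)C)cc1)c1ccc(O[Si](C(C)C)(C(C)C)C(C)C)cc1 | intermediate
6 | ethylene | C=C | starting material
7 | {2-hydroxy-2-[4-(triisopropylsilyloxy)phenyl]cyclobutyl}[4-(triisopropylsilyloxy)phenyl]methanone (racemic, not isolated) | OC1(CCC1C(=O)c1ccc(O[Si](C(C)C)(C(C)C)C(C)C)cc1)c1ccc(O[Si](C(C)C)(C(C)C)C(C)C)cc1 | intermediate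
8 | 1,5-bis[4-(triisopropylsilyloxy)phenyl]pentane-1,5-dione | O=C(CCCC(=O)c1ccc(O[Si](C(C)C)(C(C)C)C(C)C)cc1)c1ccc(O[Si](C(C)C)(C(C)C)C(C)C)cc1 | intermediate
9 | 2,4-dimethylidene-1,5-bis[4-(triisopropylsilyloxy)phenyl]pentane-1,5-dione | C=C(CC(=C)C(=O)c1ccc(O[Si](C(C)C)(C(C)C)C(C)C)cc1)C(=O)c1ccc(O[Si](C(C)C)(C(C)C)C(C)C)cc1 | intermediate
10 | (1R,5R)-2,4-dimethylidene-1,5-bis[4-(triisopropylsilyloxy)phenyl]pentane-1,5-diol | CC(C)[Si](C(C)C)(C(C)C)Oc1ccc(cc1)[C@H](O)C(=C)CC(=C)[C@@H](O)c1ccc(O[Si](C(C)C)(C(C)C)C(C)C)cc1 | intermediate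
11 | fourfold 9-BBN adduct of 10 (two C–B and two O–B bonds, not isolated) | CC(C)[Si](C(C)C)(C(C)C)Oc1ccc(cc1)[C@H](OB1C2CCCC1CCC2)[C@@H](CB1C2CCCC1CCC2)C[C@H](CB1C2CCCC1CCC2)[C@@H](OB1C2CCCC1CCC2)c1ccc(O[Si](C(C)C)(C(C)C)C(C)C)cc1 | intermediate
12 | (1R,2R,4R,5R)-2,4-bis(hydroxymethyl)-1,5-bis[4-(triisopropylsilyloxy)phenyl]pentane-1,5-diol | CC(C)[Si](C(C)C)(C(C)C)Oc1ccc(cc1)[C@H](O)[C@@H](CO)C[C@H](CO)[C@@H](O)c1ccc(O[Si](C(C)C)(C(C)C)C(C)C)cc1 | intermediate
13 | bis(4-methylbenzenesulfonate) of the two primary hydroxyls of 12 | CC(C)[Si](C(C)C)(C(C)C)Oc1ccc(cc1)[C@H](O)[C@@H](COS(=O)(=O)c1ccc(C)cc1)C[C@H](COS(=O)(=O)c1ccc(C)cc1)[C@@H](O)c1ccc(O[Si](C(C)C)(C(C)C)C(C)C)cc1 | intermediate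
14 | {(2R,3R,5R)-5-[(R)-hydroxy(4-triisopropylsilyloxyphenyl)methyl]-2-(4-triisopropylsilyloxyphenyl)oxan-3-yl}methyl 4-methylbenzenesulfonate | Cc1ccc(cc1)S(=O)(=O)OC[C@H]2C[C@@H]([C@@H](O)c3ccc(O[Si](C(C)C)(C(C)C)C(C)C)cc3)CO[C@H]2c2ccc(O[Si](C(C)C)(C(C)C)C(C)C)cc2 | intermediate
15 | (E)-4-hydroxycinnamic acid | OC(=O)/C=C/c1ccc(O)cc1 | starting material
16 | triisopropylsilyl (E)-3-[4-(triisopropylsilyloxy)phenyl]prop-2-enoate (not isolated) | CC(C)[Si](C(C)C)(C(C)C)OC(=O)/C=C/c1ccc(O[Si](C(C)C)(C(C)C)C(C)C)cc1 | intermediate
17 | (E)-3-[4-(triisopropylsilyloxy)phenyl]prop-2-enoic acid | OC(=O)/C=C/c1ccc(O[Si](C(C)C)(C(C)C)C(C)C)cc1 | intermediate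
18 | (E)-1-(2-bromoethenyl)-4-(triisopropylsilyloxy)benzene | Br/C=C/c1ccc(O[Si](C(C)C)(C(C)C)C(C)C)cc1 | intermediate
19 | primary iodide corresponding to tosylate 14 (not isolated) | IC[C@H]2C[C@@H]([C@@H](O)c3ccc(O[Si](C(C)C)(C(C)C)C(C)C)cc3)CO[C@H]2c2ccc(O[Si](C(C)C)(C(C)C)C(C)C)cc2 | intermediate
20 | tris(triisopropylsilyl) ether of the target | CC(C)[Si](C(C)C)(C(C)C)Oc1ccc(/C=C/C[C@H]2C[C@@H]([C@@H](O)c3ccc(O[Si](C(C)C)(C(C)C)C(C)C)cc3)CO[C@H]2c2ccc(O[Si](C(C)C)(C(C)C)C(C)C)cc2)cc1 | intermediate
21 | (R)-{(2R,3S,5R)-3-[(E)-3-(4-hydroxyphenyl)prop-2-enyl]-2-(4-hydroxyphenyl)oxan-5-yl}(4-hydroxyphenyl)methanol | Oc1ccc(/C=C/C[C@H]2C[C@@H]([C@@H](O)c3ccc(O)cc3)CO[C@H]2c2ccc(O)cc2)cc1 | target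

**Totals**

Total step count: 13. Longest linear sequence: 10 steps (1, 3, 4, 5, 6, 7, 8, 9, 12, 13).

**Steps most likely to fail**

Step 4. The excited chelated enol may decay unproductively (rotation to the non-chelated enol and ketonisation) faster than it is captured by the weakly donating ethylene, and prolonged irradiation may start to photolyse the product. The fallback is thermal and sets out from 2. One portion of 2 is α-methylenated (Mannich base, then elimination) to the aryl vinyl ketone 1-[4-(triisopropylsilyloxy)phenyl]prop-2-en-1-one F1. A second portion is converted with TMSOTf/Et3N into the silyl enol ether trimethyl({1-[4-(triisopropylsilyloxy)phenyl]ethenyl}oxy)silane F2. A Mukaiyama–Michael addition of F2 to F1 (TiCl4, CH2Cl2, −78 °C) then returns to the route at 8.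

Step 6. The oxazaborolidine may differentiate the aryl group and the twisted 1-substituted vinyl group only weakly, so that enantioface selection is poor, and conjugate reduction may compete. The fallback sets out from 9. Luche reduction (NaBH4, CeCl3, MeOH, −40 °C) gives the diol as a stereoisomer mixture, 2,4-dimethylidene-1,5-bis[4-(triisopropylsilyloxy)phenyl]pentane-1,5-diol F3. A Sharpless kinetic resolution (Ti(OiPr)4, D-(−)-diisopropyl tartrate, t-BuOOH, 4 Å sieves, CH2Cl2, −20 °C; tartrate chosen by the Sharpless mnemonic) should epoxidise the carbinol units of the unwanted configuration and leave the (1R,5R)-diol, returning to the route at 10.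

Step 12. The tosylate–iodide exchange may lag behind reductive homocoupling of the alkenyl bromide, the alkyl radical may be reduced instead of coupled, and some E/Z scrambling is possible. The fallback replaces the reductive radical coupling by a polar substitution. The bromide 18 is converted with Mg in THF into (E)-2-[4-(triisopropylsilyloxy)phenyl]ethenylmagnesium bromide F4. F4 (3 equiv, the first deprotonating the free hydroxyl) is coupled with tosylate 14 under copper catalysis (Li2CuCl4, THF, −20 → 0 °C, kept cold to hold back a second ring closure by the magnesium alkoxide). This returns to the route at 20.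

**Further compounds**

F1 | step 4 | 1-[4-(triisopropylsilyloxy)phenyl]prop-2-en-1-one | C=CC(=O)c1ccc(O[Si](C(C)C)(C(C)C)C(C)C)cc1
F2 | step 4 | trimethyl({1-[4-(triisopropylsilyloxy)phenyl]ethenyl}oxy)silane | C=C(O[Si](C)(C)C)c1ccc(O[Si](C(C)C)(C(C)C)C(C)C)cc1
F3 | step 6 | 2,4-dimethylidene-1,5-bis[4-(triisopropylsilyloxy)phenyl]pentane-1,5-diol (mixture of stereoisomers) | C=C(CC(=C)C(O)c1ccc(O[Si](C(C)C)(C(C)C)C(C)C)cc1)C(O)c1ccc(O[Si](C(C)C)(C(C)C)C(C)C)cc1
F4 | step 12 | (E)-2-[4-(triisopropylsilyloxy)phenyl]ethenylmagnesium bromide | Br[Mg]/C=C/c1ccc(O[Si](C(C)C)(C(C)C)C(C)C)cc1
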